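Plan
- Retrosynthesis: remove the C8 isovalerate and the C11=C13 methylene and return C1 to a protected carbinol; cut C7–C8 (opens the ten-membered ring); cut the butenolide at C7=C11 and at its acyl C–O; cut C5–C6; cut C2–C3.
- Enabling feature: C8 is a carbinol carbon and C7 is β to the lactone carbonyl C12, so the bond joining the carbocycle C1–C10 to the five-membered lactone O–C6–C7–C11–C12 links two acceptor carbons and is made reductively.
- Forward: ketone 7 (C8–C10, C1, C2) and iodoenal 11 (C3–C5) are joined by an aldol reaction; acrolein and acryloyl chloride add C6, C7, C11 and C12; the butenolide closes first (metathesis), the ten-membered ring second (cathode); methylene, ester and C1 ketone come last.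
- Stereochemistry: C10 from (R)-citramalic acid; C3 from a reagent-controlled boron aldol; the temporary C1 carbinol from a hydroxyl-directed anti reduction; C6 from a ligand-controlled alkenylchromium addition; C7 from C6 and C8 from the ring-forming transition state in the key step; Z-C4=C5 from anti-carbomagnesiation of propargyl alcohol.

Key step: step 17

Assumption: germacranolide numbering is used (ring C1–C10, lactone C6–O–C12(=O)–C11–C7, C13 = exocyclic CH2); C1 passes through the ring closure as a carbinol locked with the C10 hydroxyl in an acetonide and is oxidised afterwards, because an α-oxygenated ketone would be cleaved at the cathode and a ketal beside quaternary C10 is hard to form and to remove (TES = triethylsilyl, TBS = tert-butyldimethylsilyl).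

Step 1
Reactants: 1 (R)-citramalic acid
Product: 2 2-[(4R)-2,2,4-trimethyl-5-oxo-1,3-dioxolan-4-yl]acetic acid
Conditions: 2,2-dimethoxypropane, TsOH·H2O (cat.), rt
Reagents that add atoms: 2,2-dimethoxypropane, COC(C)(C)OC
Why: Acid-catalysed acetal exchange should close the 1,3-dioxolan-4-one on the α-hydroxy acid unit only, which masks C1 and the C10 hydroxyl and leaves the C8 carboxyl free without touching the C10 stereocentre.

Step 2
Reactants: 2 2-[(4R)-2,2,4-trimethyl-5-oxo-1,3-dioxolan-4-yl]acetic acid
Product: 4 (3R)-3-hydroxy-3-methyloxolan-2-one, via hydroxyethyl dioxolanone 3 (not isolated)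
Conditions: BH3·THF, THF, 0 °C to rt; MeOH; then TsOH·H2O (cat.), CH2Cl2, rt
Reagents that add atoms: none
Why: Chemoselective borane reduction of the free carboxylic acid beside the dioxolanone should give alcohol 3, which under acid catalysis lactonises onto the activated C1 carbonyl with loss of acetone (translactonisation), C10 being untouched.

Step 3
Reactants: 4 (3R)-3-hydroxy-3-methyloxolan-2-one
Product: 5 (2R)-2,4-dihydroxy-N-methoxy-N,2-dimethylbutanamide
Conditions: MeNHOMe·HCl, AlMe3, CH2Cl2, 0 °C to rt
Reagents that add atoms: N,O-dimethylhydroxylamine hydrochloride, CNOC.Cl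
Why: Aminolysis of the lactone by the aluminium amide formed from AlMe3 and the hydroxylamine salt (Weinreb amide formation) should open the ring to the C8 alcohol and the C1 amide.

Step 4
Reactants: 5 (2R)-2,4-dihydroxy-N-methoxy-N,2-dimethylbutanamide
Product: 6 (2R)-N-methoxy-N,2-dimethyl-2,4-bis(triethylsilyloxy)butanamide
Conditions: TESOTf, 2,6-lutidine, CH2Cl2, −78 to 0 °C
Reagents that add atoms: triethylsilyl trifluoromethanesulfonate, CC[Si](CC)(CC)OS(=O)(=O)C(F)(F)F
Why: Silylation with the silyl triflate and a hindered pyridine base should cap both the primary and the tertiary hydroxyl as TES ethers, which also stops relactonisation of 5.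

Step 5
Reactants: 6 (2R)-N-methoxy-N,2-dimethyl-2,4-bis(triethylsilyloxy)butanamide
Product: 7 (3R)-3-methyl-3,5-bis(triethylsilyloxy)pentan-2-one
Conditions: MeLi, THF, −78 to 0 °C
Reagents that add atoms: methyllithium, [Li]C
Why: Weinreb ketone synthesis, in which the chelated tetrahedral adduct resists a second addition, should deliver the methyl ketone whose methyl group becomes C2.

Step 6
Reactants: 8 propargyl alcohol
Product: 10 (Z)-3-iodo-2-methylprop-2-en-1-ol, via oxamagnesole 9 (not isolated)
Conditions: MeMgBr (2.5 equiv), CuI (10 mol%), THF, −10 °C to rt; then I2, −20 to 0 °C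
Reagents that add atoms: methylmagnesium bromide, C[Mg]Br; iodine, II
Why: Copper-catalysed anti-carbomagnesiation of the propargylic alkoxide places methyl on C4 and magnesium on C5 cis to the CH2O group through the five-membered chelate 9, and iodinolysis with retention should give the Z-iodoalkene that fixes the C4=C5 geometry.

Step 7
Reactants: 10 (Z)-3-iodo-2-methylprop-2-en-1-ol
Product: 11 (Z)-3-iodo-2-methylprop-2-enal
Conditions: MnO2, CH2Cl2, rt, dark; used at once
Reagents that add atoms: none
Why: MnO2 oxidation of the allylic alcohol is neutral and should give the Z-enal without Z/E isomerisation if the aldehyde is kept cold and dark.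

Step 8
Reactants: 7 (3R)-3-methyl-3,5-bis(triethylsilyloxy)pentan-2-one; 11 (Z)-3-iodo-2-methylprop-2-enal
Product: 13 (3R,6R,7Z)-6-hydroxy-8-iodo-3,7-dimethyl-1,3-bis(triethylsilyloxy)oct-7-en-4-one, via diisopinocampheylboron enolate 12 (not isolated)
Conditions: (−)-Ipc2BCl, Et3N, Et2O, 0 °C; 11, −78 to −25 °C; then MeOH, pH 7 buffer, H2O2, 0 °C
Reagents that add atoms: none
Why: Reagent-controlled boron aldol reaction of a methyl ketone, in which the diisopinocampheylboron enolate 12 is expected to add through a cyclic six-membered transition state to the Re face of the enal and so set C3 as R, the C3 epimer being a diastereomer that can be separated.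

Step 9
Reactants: 13 (3R,6R,7Z)-6-hydroxy-8-iodo-3,7-dimethyl-1,3-bis(triethylsilyloxy)oct-7-en-4-one
Product: 14 (3R,4R,6R,7Z)-8-iodo-3,7-dimethyl-1,3-bis(triethylsilyloxy)oct-7-ene-4,6-diol
Conditions: Me4NBH(OAc)3, MeCN/AcOH, −30 °C
Reagents that add atoms: none
Why: Evans–Saksena reduction, in which the C3 hydroxyl binds the triacetoxyborohydride and delivers hydride intramolecularly through a chair, should set the temporary C1 carbinol 1,3-anti to C3 (1R).

Step 10
Reactants: 14 (3R,4R,6R,7Z)-8-iodo-3,7-dimethyl-1,3-bis(triethylsilyloxy)oct-7-ene-4,6-diol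
Product: 16 2-[(4R,5R)-5-[(2R,3Z)-2-hydroxy-4-iodo-3-methylbut-3-en-1-yl]-2,2,4-trimethyl-1,3-dioxolan-4-yl]ethan-1-ol, via tetraol 15 (not isolated)
Conditions: CSA (cat.), MeOH, 0 °C to rt; evaporate; then 2,2-dimethoxypropane, acetone, CSA (cat.), 0 °C; NaHCO3 (aq)
Reagents that add atoms: 2,2-dimethoxypropane, COC(C)(C)OC
Why: Acid-catalysed methanolysis removes both TES ethers, and thermodynamic acetonide formation should then select the C1/C10 1,2-diol (five-membered dioxolane) over the anti C1/C3 and the C8/C10 1,3-diols, whose six-membered acetonides would carry an axial substituent.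

Step 11
Reactants: 16 acetonide diol (C8-OH and C3-OH free)
Product: 17 bis-TBS ether of 16 (C8-OTBS; C3-OTBS; Z-iodoalkene)
Conditions: TBSOTf, 2,6-lutidine, CH2Cl2, −78 to 0 °C
Reagents that add atoms: tert-butyldimethylsilyl trifluoromethanesulfonate, CC(C)(C)[Si](C)(C)OS(=O)(=O)C(F)(F)F
Why: Silylation of the primary C8 and the secondary allylic C3 hydroxyl with the silyl triflate should proceed without touching the acetonide or the iodoalkene.

Step 12
Reactants: 17 Z-iodoalkene bis-TBS ether; 18 acrolein
Product: 20 (3S,4Z,6R)-6-(TBS-oxy)-7-[(4R,5R)-5-[2-(TBS-oxy)ethyl]-2,2,5-trimethyl-1,3-dioxolan-4-yl]-5-methylhepta-1,4-dien-3-ol, via alkenylchromium dichloride 19 (not isolated)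
Conditions: CrCl2 (4 equiv), NiCl2 (cat.), chiral oxazoline–sulfonamide ligand (enantiomer matched to Re-face addition), Et3N, THF, rt
Reagents that add atoms: none
Why: Asymmetric Nozaki–Hiyama–Kishi reaction, in which zerovalent nickel inserts into the C5–I bond with retention of the Z geometry and the alkenyl group passes to trivalent chromium (19) and adds 1,2 to acrolein, C6 being set as S by the chiral sulfonamide ligand on chromium (attack on the Re face of acrolein) and its epimer being a separable diastereomer.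

Step 13
Reactants: 20 allylic alcohol (C6-OH); 21 acryloyl chloride
Product: 22 acrylate ester of 20 at the C6 oxygen
Conditions: iPr2NEt, DMAP (cat.), CH2Cl2, −20 to 0 °C
Reagents that add atoms: none
Why: Acylation of the secondary bis-allylic alcohol with the acid chloride and a hindered amine base should give the acrylate without loss of C6 configuration.

Step 14
Reactants: 22 acrylate ester
Product: 23 (5S)-5-[(1Z,3R)-3-(TBS-oxy)-4-[(4R,5R)-5-[2-(TBS-oxy)ethyl]-2,2,5-trimethyl-1,3-dioxolan-4-yl]-2-methylbut-1-en-1-yl]furan-2(5H)-one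
Conditions: second-generation Grubbs catalyst RuCl2(=CHPh)(PCy3)(H2IMes) (5–10 mol%), CH2Cl2 (2 mM), 40 °C
Reagents that add atoms: none
Why: Ring-closing metathesis between the acrylate and the monosubstituted C6 vinyl group should close the five-membered butenolide (C7=C11), the hindered trisubstituted C4=C5 alkene staying out of the reaction.

Step 15
Reactants: 23 butenolide bis-TBS ether
Product: 24 primary alcohol (C8-OH free; C3-OTBS kept)
Conditions: HF·pyridine, pyridine, THF, 0 °C
Reagents that add atoms: none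
Why: Buffered fluoride desilylation should remove the primary TBS ether much faster than the hindered secondary allylic one and leave acetonide and butenolide untouched.

Step 16
Reactants: 24 primary alcohol
Product: 25 C8 aldehyde (C1/C10 acetonide; C3-OTBS; Z-C4=C5; C6 butenolide)
Conditions: Dess–Martin periodinane, NaHCO3, CH2Cl2, 0 °C to rt
Reagents that add atoms: none
Why: Dess–Martin oxidation under buffered, non-basic conditions should give the C8 aldehyde without epimerising C6 or eliminating the β-oxygen at C10.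

Step 17
Reactants: 25 C8 aldehyde tethered to the C6-substituted butenolide
Product: 26 ten-membered hydroxy lactone (1R,3R,4Z,6R,7R,8R,10R; trans-fused saturated γ-lactone; 8-OH; 3-OTBS; 1,10-acetonide)
Conditions: divided cell, glassy carbon cathode, Pt anode, 0.1 M Et4NOTs in MeCN, dimethyl malonate (3 equiv), −2.3 V vs SCE, 25 added slowly (about 1 mM), 0 °C, about 2.1 F/mol
Reagents that add atoms: none
Why: Proposed new method: one-electron transfer at the cathode to the C8 aldehyde (or, at nearly the same potential, to the butenolide) gives a radical anion that joins C8 to C7, the β-carbon of the lactone, after which a second electron and two protons from the malonate give the saturated lactone carrying the C8 hydroxyl. The closest known reaction type is the cathodic reductive cyclisation of aldehyde- or ketone-tethered enoates to five- and six-membered rings, together with SmI2 ketyl–olefin closures of eight-membered rings. The carbocycle closes in a 10-exo-trig mode, helped by three turn elements in the chain: the Z-C4=C5 bond, the C1/C10 dioxolane and the s-trans acceptor locked in the lactone ring. C7 is set by the C6 stereocentre, because the new bond forms on the butenolide face anti to the C6 alkenyl chain and the lactone becomes trans-fused, whereas C8 is set by the orientation of the ketyl in the ring-forming transition state (oxygen turned away from the lactone) and is the less secure of the two. The step needs electron transfer to the aldehyde–butenolide pair only and ring closure ahead of hydrodimerisation, reductive C6–O cleavage or base-induced butenolide isomerisation: no ketone is present because C1 is a protected carbinol, silyl ether, acetal and trisubstituted alkene are not reducible at this potential, high dilution favours the intramolecular path, and the malonate buffers the catholyte.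

Step 18
Reactants: 26 ten-membered hydroxy lactone
Product: 30 α-methylene lactone (C11=C13; 8-OH; 3-OTBS; 1,10-acetonide), via dilithium alkoxide enolate 27 (not isolated), via Mannich base 28 (not isolated), via trimethylammonium iodide 29 (not isolated)
Conditions: LiN(iPr)2 (3 equiv), THF, −78 °C; Eschenmoser's salt, −78 to −20 °C; then MeI, MeOH, rt; then NaHCO3 (aq), CH2Cl2, rt
Reagents that add atoms: Eschenmoser's salt (N,N-dimethylmethyleneiminium iodide), C=[N+](C)C.[I-]
Why: Eschenmoser methylenation through the alkoxide–enolate dianion 27, in which a Mannich reaction at C11, N-methylation and base-induced elimination of trimethylamine should install the C11=C13 methylene without creating or losing a stereocentre.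

Step 19
Reactants: 30 α-methylene lactone with free 8-OH
Product: 31 8-O-isovalerate of 30
Conditions: isovaleric anhydride, Et3N, DMAP (cat.), CH2Cl2, 0 °C to rt
Reagents that add atoms: isovaleric anhydride, CC(C)CC(=O)OC(=O)CC(C)C
Why: DMAP-catalysed acylation of the only free hydroxyl (C8) with the anhydride should give the isovalerate with retention at C8.

Step 20
Reactants: 31 8-O-isovalerate
Product: 32 1,10-diol (1R; 3-OTBS kept)
Conditions: PPTS, MeOH, 40 °C
Reagents that add atoms: none
Why: Acid-catalysed transacetalisation with methanol should release the C1/C10 diol while the hindered secondary allylic TBS ether, the ester and the lactone survive the mildly acidic medium.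

Step 21
Reactants: 32 1,10-diol
Product: 33 C1 ketone (10-OH free; 3-OTBS)
Conditions: IBX, DMSO/THF, rt
Reagents that add atoms: none
Why: IBX oxidation should convert the secondary C1 carbinol of the 1,2-diol into the ketone without cleaving the C1–C10 bond, the tertiary C10 hydroxyl and the silylated C3 oxygen being inert.

Step 22
Reactants: 33 C1 ketone
Product: 34 target (3R,4Z,6R,7R,8R,10R)
Conditions: HF·pyridine, THF, 0 °C to rt
Reagents that add atoms: none
Why: Fluoride desilylation under mildly acidic conditions should free the C3 hydroxyl without dehydrating the β-hydroxy ketone or adding to the α-methylene lactone.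

Compound list
1 | (R)-citramalic acid, (2R)-2-hydroxy-2-methylbutanedioic acid | OC(=O)C[C@@](C)(O)C(=O)O | starting material
2 | 2-[(4R)-2,2,4-trimethyl-5-oxo-1,3-dioxolan-4-yl]acetic acid | OC(=O)C[C@@]1(C)OC(C)(C)OC1=O | intermediate
3 | (5R)-5-(2-hydroxyethyl)-2,2,5-trimethyl-1,3-dioxolan-4-one | OCC[C@@]1(C)OC(C)(C)OC1=O | intermediate (not isolated)
4 | (3R)-3-hydroxy-3-methyloxolan-2-one | O=C1OCC[C@@]1(C)O | intermediate
5 | (2R)-2,4-dihydroxy-N-methoxy-N,2-dimethylbutanamide | CON(C)C(=O)[C@](C)(O)CCO | intermediate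
6 | (2R)-N-methoxy-N,2-dimethyl-2,4-bis(triethylsilyloxy)butanamide | CON(C)C(=O)[C@](C)(O[Si](CC)(CC)CC)CCO[Si](CC)(CC)CC | intermediate
7 | (3R)-3-methyl-3,5-bis(triethylsilyloxy)pentan-2-one | CC(=O)[C@](C)(O[Si](CC)(CC)CC)CCO[Si](CC)(CC)CC | intermediate
8 | propargyl alcohol | C#CCO | starting material
9 | 4-methyl-2,5-dihydro-1,2-oxamagnesole (chelated Z-alkenylmagnesium alkoxide) | CC1=C[Mg]OC1 | intermediate (not isolated)
10 | (Z)-3-iodo-2-methylprop-2-en-1-ol | OC/C(C)=C\I | intermediate
11 | (Z)-3-iodo-2-methylprop-2-enal | O=C/C(C)=C\I | intermediate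
12 | bis[(1R,2S,3R,5R)-isopinocampheyl]boron enolate of 7 (O-boron enolate at C1=C2) | C=C(OB([C@H]1[C@H](C)[C@H]2C[C@@H](C1)C2(C)C)[C@H]1[C@H](C)[C@H]2C[C@@H](C1)C2(C)C)[C@](C)(O[Si](CC)(CC)CC)CCO[Si](CC)(CC)CC | intermediate (not isolated)
13 | (3R,6R,7Z)-6-hydroxy-8-iodo-3,7-dimethyl-1,3-bis(triethylsilyloxy)oct-7-en-4-one | CC[Si](CC)(CC)OCC[C@@](C)(O[Si](CC)(CC)CC)C(=O)C[C@@H](O)/C(C)=C\I | intermediate
14 | (3R,4R,6R,7Z)-8-iodo-3,7-dimethyl-1,3-bis(triethylsilyloxy)oct-7-ene-4,6-diol | CC[Si](CC)(CC)OCC[C@@](C)(O[Si](CC)(CC)CC)[C@H](O)C[C@@H](O)/C(C)=C\I | intermediate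
15 | (3R,4R,6R,7Z)-8-iodo-3,7-dimethyloct-7-ene-1,3,4,6-tetraol | OCC[C@@](C)(O)[C@H](O)C[C@@H](O)/C(C)=C\I | intermediate (not isolated)
16 | 2-[(4R,5R)-5-[(2R,3Z)-2-hydroxy-4-iodo-3-methylbut-3-en-1-yl]-2,2,4-trimethyl-1,3-dioxolan-4-yl]ethan-1-ol | OCC[C@@]1(C)OC(C)(C)O[C@@H]1C[C@@H](O)/C(C)=C\I | intermediate
17 | bis-TBS ether of 16 (C8-OTBS, C3-OTBS, C1/C10 acetonide, Z-C4=C5–I) | CC(C)(C)[Si](C)(C)OCC[C@@]1(C)OC(C)(C)O[C@@H]1C[C@@H](O[Si](C)(C)C(C)(C)C)/C(C)=C\I | intermediate
18 | acrolein | C=CC=O | starting material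
19 | alkenylchromium dichloride from 17 (trivalent chromium in place of iodine at C5) | CC(C)(C)[Si](C)(C)OCC[C@@]1(C)OC(C)(C)O[C@@H]1C[C@@H](O[Si](C)(C)C(C)(C)C)/C(C)=C\[Cr](Cl)Cl | intermediate (not isolated)
20 | (3S,4Z,6R)-6-(TBS-oxy)-7-[(4R,5R)-5-[2-(TBS-oxy)ethyl]-2,2,5-trimethyl-1,3-dioxolan-4-yl]-5-methylhepta-1,4-dien-3-ol (C6 allylic alcohol) | CC(C)(C)[Si](C)(C)OCC[C@@]1(C)OC(C)(C)O[C@@H]1C[C@@H](O[Si](C)(C)C(C)(C)C)/C(C)=C\[C@@H](O)C=C | intermediate
21 | acryloyl chloride | C=CC(=O)Cl | starting material
22 | acrylate ester of 20 at the C6 oxygen | CC(C)(C)[Si](C)(C)OCC[C@@]1(C)OC(C)(C)O[C@@H]1C[C@@H](O[Si](C)(C)C(C)(C)C)/C(C)=C\[C@@H](OC(=O)C=C)C=C | intermediate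
23 | (5S)-5-[(1Z,3R)-3-(TBS-oxy)-4-[(4R,5R)-5-[2-(TBS-oxy)ethyl]-2,2,5-trimethyl-1,3-dioxolan-4-yl]-2-methylbut-1-en-1-yl]furan-2(5H)-one | CC(C)(C)[Si](C)(C)OCC[C@@]1(C)OC(C)(C)O[C@@H]1C[C@@H](O[Si](C)(C)C(C)(C)C)/C(C)=C\[C@H]2OC(=O)C=C2 | intermediate
24 | primary alcohol from 23 (C8-OH free, C3-OTBS, C1/C10 acetonide, C6 butenolide) | OCC[C@@]1(C)OC(C)(C)O[C@@H]1C[C@@H](O[Si](C)(C)C(C)(C)C)/C(C)=C\[C@H]2OC(=O)C=C2 | intermediate
25 | C8 aldehyde from 24 (key-step precursor; 1R,3R,10R, 6S, 4Z) | O=CC[C@@]1(C)OC(C)(C)O[C@@H]1C[C@@H](O[Si](C)(C)C(C)(C)C)/C(C)=C\[C@H]2OC(=O)C=C2 | intermediate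
26 | ten-membered carbocycle trans-fused at C6/C7 to the saturated γ-lactone (C11 is CH2); 8-OH, 3-OTBS, 1,10-O-isopropylidene; 1R,3R,4Z,6R,7R,8R,10R | O=C1C[C@@H]2[C@H](O)C[C@@]3(C)OC(C)(C)O[C@@H]3C[C@@H](O[Si](C)(C)C(C)(C)C)/C(C)=C\[C@H]2O1 | intermediate
27 | dilithium C8-alkoxide C11-enolate of 26 | [Li]OC1=C[C@@H]2[C@H](O[Li])C[C@@]3(C)OC(C)(C)O[C@@H]3C[C@@H](O[Si](C)(C)C(C)(C)C)/C(C)=C\[C@H]2O1 | intermediate (not isolated)
28 | Mannich base, 11-(dimethylaminomethyl) derivative of 26 (C11 configuration not defined) | CN(C)CC1C(=O)O[C@@H]2/C=C(/C)[C@H](O[Si](C)(C)C(C)(C)C)C[C@H]3OC(C)(C)O[C@]3(C)C[C@@H](O)[C@@H]12 | intermediate (not isolated)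
29 | trimethylammonium iodide of 28 | C[N+](C)(C)CC1C(=O)O[C@@H]2/C=C(/C)[C@H](O[Si](C)(C)C(C)(C)C)C[C@H]3OC(C)(C)O[C@]3(C)C[C@@H](O)[C@@H]12.[I-] | intermediate (not isolated)
30 | α-methylene lactone (C11=C13), 8-OH, 3-OTBS, 1,10-O-isopropylidene; 1R,3R,4Z,6R,7R,8R,10R | C=C1C(=O)O[C@@H]2/C=C(/C)[C@H](O[Si](C)(C)C(C)(C)C)C[C@H]3OC(C)(C)O[C@]3(C)C[C@@H](O)[C@@H]12 | intermediate
31 | 8-O-(3-methylbutanoyl) ester of 30 | C=C1C(=O)O[C@@H]2/C=C(/C)[C@H](O[Si](C)(C)C(C)(C)C)C[C@H]3OC(C)(C)O[C@]3(C)C[C@@H](OC(=O)CC(C)C)[C@@H]12 | intermediate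
32 | 1,10-diol from 31 (1R-carbinol, 10-OH, 3-OTBS, 8-O-isovalerate) | C=C1C(=O)O[C@@H]2/C=C(/C)[C@H](O[Si](C)(C)C(C)(C)C)C[C@@H](O)[C@](C)(O)C[C@@H](OC(=O)CC(C)C)[C@@H]12 | intermediate
33 | C1 ketone from 32 (10-OH, 3-OTBS, 8-O-isovalerate) | C=C1C(=O)O[C@@H]2/C=C(/C)[C@H](O[Si](C)(C)C(C)(C)C)CC(=O)[C@](C)(O)C[C@@H](OC(=O)CC(C)C)[C@@H]12 | intermediate
34 | target: 1-oxo-3,10-dihydroxy-8-O-isovaleryl germacra-4(Z),11(13)-dien-6,12-olide (3R,6R,7R,8R,10R) | C=C1C(=O)O[C@@H]2/C=C(/C)[C@H](O)CC(=O)[C@](C)(O)C[C@@H](OC(=O)CC(C)C)[C@@H]12 | target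

Total step count: 22. Longest linear sequence: 20 steps (steps 1–5 and 8–22, from (R)-citramalic acid); steps 6–7 make the iodoenal branch.

Steps most likely to fail

Step 17. The cyclisation may lose out to hydrodimerisation or plain reduction of the aldehyde, to reductive opening of the allylic C6–O bond in the butenolide radical anion, or to base-induced migration of the butenolide double bond; ring closure may also be too slow, or facial control at C8 poor.

Step 12. Facial selectivity at C6 may be poor because the ligand has to control a hindered trisubstituted alkenylchromium, and oxidative addition may be sluggish. The fallback makes C6–C7 instead of C5–C6 and sets out from 17. Iodine–lithium exchange (tBuLi, Et2O, −78 °C) and formylation with DMF would give the Z-enal F1. Addition of methyl propiolate under Me2Zn and the ProPhenol ligand enantiomer that directs the alkyne to the Si face of the aldehyde (catalytic asymmetric alkynylation of an enal) would give the γ-hydroxy ynoate F2. Semihydrogenation over Pd/CaCO3 poisoned with Pb(OAc)2 and quinoline would give the Z-hydroxy enoate F3, which lactonises with loss of methanol. The route is rejoined at 23, and steps 13 and 14 are not needed.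

Step 18. The C8 lithium alkoxide may attack C12 before the lactone is enolised, which would shift the lactone from the C6 to the C8 oxygen, and double deprotonation may be incomplete. The fallback removes the alkoxide from the reaction and sets out from 26. TESOTf and 2,6-lutidine would give the C8 triethylsilyl ether F4. LiN(SiMe3)2 followed by Eschenmoser's salt would give the Mannich base F5, MeI its methiodide F6, and NaHCO3 the α-methylene lactone silyl ether F7. HF·pyridine buffered with pyridine at −10 °C would remove the secondary TES ether in the presence of the hindered TBS ether and the acetonide. The route is rejoined at 30.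

Further compounds
F1 | step 12 | Z-enal from 17 (CHO in place of iodine, C6 aldehyde) | CC(C)(C)[Si](C)(C)OCC[C@@]1(C)OC(C)(C)O[C@@H]1C[C@@H](O[Si](C)(C)C(C)(C)C)/C(C)=C\C=O
F2 | step 12 | methyl γ-hydroxy ynoate (C6 carbinol, C7≡C11, C12 methyl ester) | CC(C)(C)[Si](C)(C)OCC[C@@]1(C)OC(C)(C)O[C@@H]1C[C@@H](O[Si](C)(C)C(C)(C)C)/C(C)=C\[C@@H](O)C#CC(=O)OC
F3 | step 12 | methyl (Z)-γ-hydroxy enoate from F2 | CC(C)(C)[Si](C)(C)OCC[C@@]1(C)OC(C)(C)O[C@@H]1C[C@@H](O[Si](C)(C)C(C)(C)C)/C(C)=C\[C@@H](O)/C=C\C(=O)OC
F4 | step 18 | C8 triethylsilyl ether of 26 | O=C1C[C@@H]2[C@H](O[Si](CC)(CC)CC)C[C@@]3(C)OC(C)(C)O[C@@H]3C[C@@H](O[Si](C)(C)C(C)(C)C)/C(C)=C\[C@H]2O1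
F5 | step 18 | Mannich base of F4 (11-dimethylaminomethyl, C11 configuration not defined) | CN(C)CC1C(=O)O[C@@H]2/C=C(/C)[C@H](O[Si](C)(C)C(C)(C)C)C[C@H]3OC(C)(C)O[C@]3(C)C[C@@H](O[Si](CC)(CC)CC)[C@@H]12
F6 | step 18 | trimethylammonium iodide of F5 | C[N+](C)(C)CC1C(=O)O[C@@H]2/C=C(/C)[C@H](O[Si](C)(C)C(C)(C)C)C[C@H]3OC(C)(C)O[C@]3(C)C[C@@H](O[Si](CC)(CC)CC)[C@@H]12.[I-]
F7 | step 18 | C8 triethylsilyl ether of 30 | C=C1C(=O)O[C@@H]2/C=C(/C)[C@H](O[Si](C)(C)C(C)(C)C)C[C@H]3OC(C)(C)O[C@]3(C)C[C@@H](O[Si](CC)(CC)CC)[C@@H]12
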